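The hexasubstituted benzene ring of the chroman (C4a, C5, C6, C7, C8, C8a) is disconnected at C7–C8, C4a–C8a and C6–C7 into a 3-benzyloxy-4-methyl-2-prenylcyclobutenone and a triisopropylsiloxyalkyne that carries the 3-phenylpropanoyl group as its dioxolane. One thermal vinylketene–alkyne benzannulation builds this ring with all six substituents and exploits its three alternating oxygens: they emerge as benzyl ether (C5), free phenol (C7) and silyl ether (C8a), so only O1 on C8a can later open the (S)-epoxide made from the C4a prenyl group. That closure forms the pyran ring and carries the epoxide configuration into C3.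

Key step: step 6

Remark on the chemistry: atoms are numbered as in the chroman (O1, C2, C3, C4, C4a, C5–C8, C8a); the C5 oxygen is carried as a benzyl ether because an ethyl ether there could only be cleaved at the end by Lewis acids that also open the chroman; the L-fructose-derived Shi ketone is assumed to be available.

Step 1
Reactants: 1 benzyl alcohol; 2 trichloroethylene
Product: 3 benzyl (E)-1,2-dichlorovinyl ether
Conditions: KH, THF, 0 °C; then 2, −78 °C → rt
Reagents that add atoms: none
Why: Potassium benzyloxide dehydrochlorinates trichloroethylene to dichloroacetylene and adds to it anti, the standard alkoxide addition–elimination route to (E)-1,2-dichlorovinyl ethers.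

Step 2
Reactants: 3 benzyl (E)-1,2-dichlorovinyl ether; 4 1-bromo-3-methylbut-2-ene
Product: 7 1-(benzyloxy)-5-methylhex-4-en-1-yne, via chloroalkyne 5 (not isolated), via lithium alkoxyacetylide 6 (not isolated)
Conditions: n-BuLi (2.2 equiv), THF, −78 °C; then 4, DMPU, −78 → 0 °C; work-up and chromatography below 25 °C
Reagents that add atoms: none
Why: n-BuLi effects β-elimination to the chloroalkyne and chlorine–lithium exchange to the lithium alkoxyacetylide, whose SN2 alkylation by the primary allylic bromide (acetylide alkylation) should give the ynol ether, which is kept cold because benzyl ynol ethers rearrange sigmatropically on warming.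

Step 3
Reactants: 7 1-(benzyloxy)-5-methylhex-4-en-1-yne; 8 propanoyl chloride
Product: 10 3-(benzyloxy)-4-methyl-2-(3-methylbut-2-en-1-yl)cyclobut-2-en-1-one (racemic), via methylketene 9 (not isolated)
Conditions: Et3N, Et2O, slow addition of 8 (excess), 0 °C → rt
Reagents that add atoms: none
Why: Triethylamine generates methylketene from 8, and its [2+2] cycloaddition with the ynol ether (ketene–alkyne cycloaddition) is steered by attack of the nucleophilic prenyl-bearing alkyne carbon on the ketene carbonyl carbon, so that the alkoxy carbon ends next to the CHMe carbon; the C4 centre is racemic and is erased in step 6.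

Step 4
Reactants: 11 ethyl 2-oxo-4-phenylbutanoate
Product: 12 ethyl 2-(2-phenylethyl)-1,3-dioxolane-2-carboxylate
Conditions: (TMSOCH2)2, TMSOTf (cat.), CH2Cl2, −78 °C → rt
Reagents that add atoms: 1,2-bis(trimethylsilyloxy)ethane, C[Si](C)(C)OCCO[Si](C)(C)C
Why: Noyori ketalisation with the bis-silyl ether under TMSOTf catalysis should convert the activated ketone into the dioxolane without water and without transesterification of the ethyl ester.

Step 5
Reactants: 12 ethyl 2-(2-phenylethyl)-1,3-dioxolane-2-carboxylate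
Product: 15 triisopropyl{[2-(2-phenylethyl)-1,3-dioxolan-2-yl]ethynyloxy}silane, via lithium dibromoenolate 13 (not isolated), via lithium ynolate 14 (not isolated)
Conditions: CH2Br2, lithium 2,2,6,6-tetramethylpiperidide (from n-BuLi and the amine), THF, −78 °C; n-BuLi (excess), −78 → 25 °C; TIPSCl, −78 °C → rt
Reagents that add atoms: dibromomethane, BrCBr; chlorotriisopropylsilane, CC(C)[Si](Cl)(C(C)C)C(C)C
Why: Kowalski ester homologation, in which LiCHBr2 adds to the ester, bromine–lithium exchange on the dibromo enolate triggers 1,2-migration of the ketal-bearing carbon to give the ynolate, and the bulky silyl chloride traps it on oxygen.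

Step 6
Reactants: 10 3-(benzyloxy)-4-methyl-2-(3-methylbut-2-en-1-yl)cyclobut-2-en-1-one (1.3 equiv); 15 triisopropyl{[2-(2-phenylethyl)-1,3-dioxolan-2-yl]ethynyloxy}silane
Product: 20 5-(benzyloxy)-6-methyl-4-(3-methylbut-2-en-1-yl)-2-[2-(2-phenylethyl)-1,3-dioxolan-2-yl]-3-[(triisopropylsilyl)oxy]phenol, via vinylketene 16 (not isolated), via vinylcyclobutenone 17 (not isolated), via dienylketene 18 (not isolated), via cyclohexadienone 19 (not isolated)
Conditions: toluene (0.5 M), 80 °C then 110 °C, sealed tube, Ar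
Reagents that add atoms: none
Why: Four-electron electrocyclic opening of 10 gives vinylketene 16, whose ketene C=C adds the electron-rich alkyne 15 in a [2+2] cycloaddition to 17; a second four-electron opening gives dienylketene 18, 6π-electrocyclisation gives 19, and enolisation gives phenol 20. The closest known reaction type is the Danheiser benzannulation of cyclobutenones with siloxyalkynes to resorcinol monosilyl ethers, run here with a 3-alkoxycyclobutenone so that a phloroglucinol pattern results. The benzene ring is closed by the thermal 6π-electrocyclisation of 18, which forms C6–C7 after the cycloaddition has formed C7–C8 and C4a–C8a. No stereocentre is formed, and the racemic C4 of 10 becomes the aromatic C6. The step needs a regioselective ketene–alkyne union, and the polarised siloxyalkyne secures it: its nucleophilic carbon (the one bearing the dioxolane) attacks the ketene carbonyl carbon, so the silyloxy carbon ends next to the prenyl-bearing carbon. The three oxygens should therefore emerge differentiated (C7 OH, C8a OTIPS, C5 OBn), and the reversible ring openings should funnel either alkene geometry of 18 to the product.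

Step 7
Reactants: 20 5-(benzyloxy)-6-methyl-4-(3-methylbut-2-en-1-yl)-2-[2-(2-phenylethyl)-1,3-dioxolan-2-yl]-3-[(triisopropylsilyl)oxy]phenol
Product: 21 2-{2,4-bis(benzyloxy)-3-methyl-5-(3-methylbut-2-en-1-yl)-6-[(triisopropylsilyl)oxy]phenyl}-2-(2-phenylethyl)-1,3-dioxolane
Conditions: BnBr, K2CO3, Bu4NI (cat.), DMF, rt
Reagents that add atoms: benzyl bromide, BrCc1ccccc1
Why: Williamson etherification of the only free phenol masks it against oxidation in step 8 with a group that leaves together with the C5 benzyl ether in step 10, while the mild carbonate base should leave the hindered aryl silyl ether intact.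

Step 8
Reactants: 21 2-{2,4-bis(benzyloxy)-3-methyl-5-(3-methylbut-2-en-1-yl)-6-[(triisopropylsilyl)oxy]phenyl}-2-(2-phenylethyl)-1,3-dioxolane
Product: 22 2-{2,4-bis(benzyloxy)-5-{[(2S)-3,3-dimethyloxiran-2-yl]methyl}-3-methyl-6-[(triisopropylsilyl)oxy]phenyl}-2-(2-phenylethyl)-1,3-dioxolane
Conditions: L-fructose-derived Shi ketone (1,2:4,5-di-O-isopropylidene-β-L-erythro-2,3-hexodiulo-2,6-pyranose, 0.3 equiv), KHSO5 (as 2KHSO5·KHSO4·K2SO4), K2CO3, Bu4NHSO4, aq. Na2B4O7/Na2H2EDTA buffer (pH 10.5), MeCN–CH2(OMe)2, 0 °C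
Reagents that add atoms: potassium peroxymonosulfate, [K+].[O-]S(=O)(=O)OO
Why: Shi asymmetric epoxidation, in which the dioxirane formed from the L-fructose-derived ketone transfers oxygen to the trisubstituted alkene through the spiro transition state on the face opposite to that used by the D-fructose-derived ketone (which gives (R) for R–CH=CMe2 alkenes), so that the oxirane CH carbon is set as (S) under catalyst control.

Step 9
Reactants: 22 2-{2,4-bis(benzyloxy)-5-{[(2S)-3,3-dimethyloxiran-2-yl]methyl}-3-methyl-6-[(triisopropylsilyl)oxy]phenyl}-2-(2-phenylethyl)-1,3-dioxolane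
Product: 25 1-[(3S)-5,7-bis(benzyloxy)-3-hydroxy-2,2,6-trimethyl-3,4-dihydro-2H-chromen-8-yl]-3-phenylpropan-1-one, via epoxy phenol 23 (not isolated), via chromanol ketal 24 (not isolated)
Conditions: Bu4NF/AcOH (1:1), THF, 0 °C; extractive work-up; CSA (0.2 equiv), CH2Cl2, −20 → 0 °C; then 2 M aq. HCl, THF, rt
Reagents that add atoms: water, O
Why: Buffered fluoride frees only the C8a phenol without forming the phenoxide that would favour 5-exo attack, the Brønsted acid then directs this phenol to the tertiary epoxide carbon (6-endo epoxide opening with Markovnikov selectivity, no bond to C3 being touched, so it stays (S)), and aqueous acid hydrolyses the crowded dioxolane to the aryl ketone.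

Step 10
Reactants: 25 1-[(3S)-5,7-bis(benzyloxy)-3-hydroxy-2,2,6-trimethyl-3,4-dihydro-2H-chromen-8-yl]-3-phenylpropan-1-one
Product: 26 1-[(3S)-3,5,7-trihydroxy-2,2,6-trimethyl-3,4-dihydro-2H-chromen-8-yl]-3-phenylpropan-1-one (the target)
Conditions: H2 (1 atm), Pd/C, EtOAc, rt
Reagents that add atoms: none
Why: Catalytic hydrogenolysis should cleave both benzyl aryl ethers under neutral conditions that leave the chroman ether, the secondary alcohol and the hydrogen-bonded aryl ketone untouched.

Compound list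

1 | benzyl alcohol | OCc1ccccc1 | starting material
2 | trichloroethylene | ClC=C(Cl)Cl | starting material
3 | benzyl (E)-1,2-dichlorovinyl ether | Cl/C=C(/Cl)OCc1ccccc1 | intermediate
4 | 1-bromo-3-methylbut-2-ene (prenyl bromide) | CC(C)=CCBr | starting material
5 | (benzyloxy)chloroethyne | ClC#COCc1ccccc1 | intermediate (not isolated)
6 | lithium (benzyloxy)acetylide | [Li]C#COCc1ccccc1 | intermediate (not isolated)
7 | 1-(benzyloxy)-5-methylhex-4-en-1-yne | CC(C)=CCC#COCc1ccccc1 | intermediate
8 | propanoyl chloride | CCC(=O)Cl | starting material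
9 | methylketene (prop-1-en-1-one) | CC=C=O | intermediate (not isolated)
10 | 3-(benzyloxy)-4-methyl-2-(3-methylbut-2-en-1-yl)cyclobut-2-en-1-one, racemic | CC1C(=O)C(CC=C(C)C)=C1OCc2ccccc2 | intermediate
11 | ethyl 2-oxo-4-phenylbutanoate | CCOC(=O)C(=O)CCc1ccccc1 | starting material
12 | ethyl 2-(2-phenylethyl)-1,3-dioxolane-2-carboxylate | CCOC(=O)C1(CCc2ccccc2)OCCO1 | intermediate
13 | lithium 2,2-dibromo-1-[2-(2-phenylethyl)-1,3-dioxolan-2-yl]ethen-1-olate | [Li+].[O-]C(=C(Br)Br)C1(CCc2ccccc2)OCCO1 | intermediate (not isolated)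
14 | lithium 2-[2-(2-phenylethyl)-1,3-dioxolan-2-yl]ethyn-1-olate | [Li+].[O-]C#CC1(CCc2ccccc2)OCCO1 | intermediate (not isolated)
15 | triisopropyl{[2-(2-phenylethyl)-1,3-dioxolan-2-yl]ethynyloxy}silane | CC(C)[Si](OC#CC1(CCc2ccccc2)OCCO1)(C(C)C)C(C)C | intermediate
16 | 3-(benzyloxy)-2-(3-methylbut-2-en-1-yl)penta-1,3-dien-1-one (vinylketene, alkene geometry not fixed) | CC=C(OCc1ccccc1)C(CC=C(C)C)=C=O | intermediate (not isolated)
17 | 4-[1-(benzyloxy)prop-1-en-1-yl]-4-(3-methylbut-2-en-1-yl)-2-[2-(2-phenylethyl)-1,3-dioxolan-2-yl]-3-[(triisopropylsilyl)oxy]cyclobut-2-en-1-one, racemic | CC=C(OCc1ccccc1)C2(CC=C(C)C)C(=O)C(C3(CCc4ccccc4)OCCO3)=C2O[Si](C(C)C)(C(C)C)C(C)C | intermediate (not isolated)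
18 | 5-(benzyloxy)-4-(3-methylbut-2-en-1-yl)-2-[2-(2-phenylethyl)-1,3-dioxolan-2-yl]-3-[(triisopropylsilyl)oxy]hepta-1,3,5-trien-1-one (dienylketene) | CC=C(OCc1ccccc1)C(CC=C(C)C)=C(O[Si](C(C)C)(C(C)C)C(C)C)C(=C=O)C2(CCc3ccccc3)OCCO2 | intermediate (not isolated)
19 | 5-(benzyloxy)-6-methyl-4-(3-methylbut-2-en-1-yl)-2-[2-(2-phenylethyl)-1,3-dioxolan-2-yl]-3-[(triisopropylsilyl)oxy]cyclohexa-2,4-dien-1-one, racemic | CC1C(=O)C(C2(CCc3ccccc3)OCCO2)=C(O[Si](C(C)C)(C(C)C)C(C)C)C(CC=C(C)C)=C1OCc4ccccc4 | intermediate (not isolated)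
20 | 5-(benzyloxy)-6-methyl-4-(3-methylbut-2-en-1-yl)-2-[2-(2-phenylethyl)-1,3-dioxolan-2-yl]-3-[(triisopropylsilyl)oxy]phenol | Cc1c(O)c(C2(CCc3ccccc3)OCCO2)c(O[Si](C(C)C)(C(C)C)C(C)C)c(CC=C(C)C)c1OCc4ccccc4 | intermediate
21 | 2-{2,4-bis(benzyloxy)-3-methyl-5-(3-methylbut-2-en-1-yl)-6-[(triisopropylsilyl)oxy]phenyl}-2-(2-phenylethyl)-1,3-dioxolane | Cc1c(OCc2ccccc2)c(C3(CCc4ccccc4)OCCO3)c(O[Si](C(C)C)(C(C)C)C(C)C)c(CC=C(C)C)c1OCc5ccccc5 | intermediate
22 | 2-{2,4-bis(benzyloxy)-5-{[(2S)-3,3-dimethyloxiran-2-yl]methyl}-3-methyl-6-[(triisopropylsilyl)oxy]phenyl}-2-(2-phenylethyl)-1,3-dioxolane | Cc1c(OCc2ccccc2)c(C3(CCc4ccccc4)OCCO3)c(O[Si](C(C)C)(C(C)C)C(C)C)c(C[C@@H]5OC5(C)C)c1OCc6ccccc6 | intermediate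
23 | 3,5-bis(benzyloxy)-2-{[(2S)-3,3-dimethyloxiran-2-yl]methyl}-4-methyl-6-[2-(2-phenylethyl)-1,3-dioxolan-2-yl]phenol | Cc1c(OCc2ccccc2)c(C3(CCc4ccccc4)OCCO3)c(O)c(C[C@@H]5OC5(C)C)c1OCc6ccccc6 | intermediate (not isolated)
24 | (3S)-5,7-bis(benzyloxy)-2,2,6-trimethyl-8-[2-(2-phenylethyl)-1,3-dioxolan-2-yl]-3,4-dihydro-2H-chromen-3-ol | Cc1c(OCc3ccccc3)c2c(c(C4(CCc5ccccc5)OCCO4)c1OCc6ccccc6)OC(C)(C)[C@@H](O)C2 | intermediate (not isolated)
25 | 1-[(3S)-5,7-bis(benzyloxy)-3-hydroxy-2,2,6-trimethyl-3,4-dihydro-2H-chromen-8-yl]-3-phenylpropan-1-one | Cc1c(OCc3ccccc3)c2c(c(C(=O)CCc4ccccc4)c1OCc5ccccc5)OC(C)(C)[C@@H](O)C2 | intermediate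
26 | 1-[(3S)-3,5,7-trihydroxy-2,2,6-trimethyl-3,4-dihydro-2H-chromen-8-yl]-3-phenylpropan-1-one | Cc1c(O)c2c(c(C(=O)CCc3ccccc3)c1O)OC(C)(C)[C@@H](O)C2 | target

Total step count: 10. Longest linear sequence: 8 steps (steps 1, 2, 3, 6, 7, 8, 9, 10); steps 4 and 5 form the second branch.

Steps most likely to fail

Step 6. The crowded [2+2] union of a fully substituted vinylketene with an alkyne whose reacting carbon sits next to a quaternary ketal may be slower than vinylketene dimerisation or than trapping of the ketene by the phenol product, so that little arene forms. The fallback is classical aromatic chemistry; it sets out from 4 and comes back at 26. Commercial 2-methylbenzene-1,3,5-triol is acylated with 3-phenylpropanoyl chloride (AlCl3, PhNO2, Friedel–Crafts) to 1-(2,4,6-trihydroxy-3-methylphenyl)-3-phenylpropan-1-one F1. C-Prenylation at the one free ring carbon with 4 (aq. KOH, 0 °C) should give 1-[2,4,6-trihydroxy-3-methyl-5-(3-methylbut-2-en-1-yl)phenyl]-3-phenylpropan-1-one F2. The para hydroxyl, the only one not hydrogen-bonded to the ketone and the most acidic, is benzylated (BnBr, 1 equiv, K2CO3, acetone) to 1-[4-(benzyloxy)-2,6-dihydroxy-3-methyl-5-(3-methylbut-2-en-1-yl)phenyl]-3-phenylpropan-1-one F3, which leaves a single free hydroxyl next to the prenyl group. Oxidative cyclisation with DDQ (benzene, reflux) should give the chromene 1-[5-(benzyloxy)-7-hydroxy-2,2,6-trimethyl-2H-chromen-8-yl]-3-phenylpropan-1-one F4, and benzylation (BnBr, K2CO3, DMF, 60 °C) the chromene 1-[5,7-bis(benzyloxy)-2,2,6-trimethyl-2H-chromen-8-yl]-3-phenylpropan-1-one F5. Jacobsen epoxidation with the (S,S)-configured chloro manganese complex of N,N'-bis(3,5-di-tert-butylsalicylidene)-1,2-cyclohexanediamine (trivalent manganese), NaOCl and 4-phenylpyridine N-oxide should give 1-[(3S,4S)-5,7-bis(benzyloxy)-3,4-epoxy-2,2,6-trimethyl-3,4-dihydro-2H-chromen-8-yl]-3-phenylpropan-1-one F6. Hydrogenation (H2, Pd/C, EtOAc) then cleaves the benzylic C4–O bond and both benzyl ethers to give 26.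

Step 9. Attack of the freed phenol on the secondary epoxide carbon (5-exo, giving a dihydrobenzofuran) or hydration of the epoxide may compete with the 6-endo closure, and early loss of the ketal may slow the phenol by hydrogen bonding. The fallback avoids intramolecular epoxide opening; it sets out from 21 and comes back at 26. Bu4NF (THF, 0 °C) should give 3,5-bis(benzyloxy)-4-methyl-2-(3-methylbut-2-en-1-yl)-6-[2-(2-phenylethyl)-1,3-dioxolan-2-yl]phenol F7, and aqueous HCl in THF the ketone 1-[2,4-bis(benzyloxy)-6-hydroxy-3-methyl-5-(3-methylbut-2-en-1-yl)phenyl]-3-phenylpropan-1-one F8. DDQ closes F8 to the chromene 1-[5,7-bis(benzyloxy)-2,2,6-trimethyl-2H-chromen-8-yl]-3-phenylpropan-1-one F5, a cyclisation that cannot give a five-membered ring. The (S,S)-Jacobsen epoxidation described above then gives the (3S,4S)-epoxide 1-[(3S,4S)-5,7-bis(benzyloxy)-3,4-epoxy-2,2,6-trimethyl-3,4-dihydro-2H-chromen-8-yl]-3-phenylpropan-1-one F6, and H2 with Pd/C gives 26, with C3 set by the chromene epoxidation.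

Step 3. Methylketene may dimerise or oligomerise faster than it is captured by the ynol ether, and the slow addition needed may let the heat-sensitive ynol ether decay. The fallback uses a more electrophilic ketene and a reductive step; it sets out from 7 and comes back at 10. Chloro(methyl)ketene F9, generated from 2-chloropropanoyl chloride and Et3N, should add to 7 with the same regiochemistry to give 3-(benzyloxy)-4-chloro-4-methyl-2-(3-methylbut-2-en-1-yl)cyclobut-2-en-1-one F10. Zinc dust with AcOH and TMEDA in EtOH, the usual dechlorination of 4-chlorocyclobutenones, then gives 10.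

Further compounds

F1 | step 6 | 1-(2,4,6-trihydroxy-3-methylphenyl)-3-phenylpropan-1-one | Cc1c(O)cc(O)c(C(=O)CCc2ccccc2)c1O
F2 | step 6 | 1-[2,4,6-trihydroxy-3-methyl-5-(3-methylbut-2-en-1-yl)phenyl]-3-phenylpropan-1-one | Cc1c(O)c(CC=C(C)C)c(O)c(C(=O)CCc2ccccc2)c1O
F3 | step 6 | 1-[4-(benzyloxy)-2,6-dihydroxy-3-methyl-5-(3-methylbut-2-en-1-yl)phenyl]-3-phenylpropan-1-one | Cc1c(OCc2ccccc2)c(CC=C(C)C)c(O)c(C(=O)CCc3ccccc3)c1O
F4 | step 6 | 1-[5-(benzyloxy)-7-hydroxy-2,2,6-trimethyl-2H-chromen-8-yl]-3-phenylpropan-1-one | Cc1c(OCc2ccccc2)c3C=CC(C)(C)Oc3c(C(=O)CCc4ccccc4)c1O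
F5 | step 6 | 1-[5,7-bis(benzyloxy)-2,2,6-trimethyl-2H-chromen-8-yl]-3-phenylpropan-1-one | Cc1c(OCc2ccccc2)c3C=CC(C)(C)Oc3c(C(=O)CCc4ccccc4)c1OCc5ccccc5
F6 | step 6 | 1-[(3S,4S)-5,7-bis(benzyloxy)-3,4-epoxy-2,2,6-trimethyl-3,4-dihydro-2H-chromen-8-yl]-3-phenylpropan-1-one | Cc1c(OCc2ccccc2)c3[C@@H]4O[C@@H]4C(C)(C)Oc3c(C(=O)CCc5ccccc5)c1OCc6ccccc6
F7 | step 9 | 3,5-bis(benzyloxy)-4-methyl-2-(3-methylbut-2-en-1-yl)-6-[2-(2-phenylethyl)-1,3-dioxolan-2-yl]phenol | Cc1c(OCc2ccccc2)c(C3(CCc4ccccc4)OCCO3)c(O)c(CC=C(C)C)c1OCc5ccccc5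
F8 | step 9 | 1-[2,4-bis(benzyloxy)-6-hydroxy-3-methyl-5-(3-methylbut-2-en-1-yl)phenyl]-3-phenylpropan-1-one | Cc1c(OCc2ccccc2)c(C(=O)CCc3ccccc3)c(O)c(CC=C(C)C)c1OCc4ccccc4
F9 | step 3 | chloro(methyl)ketene (2-chloroprop-1-en-1-one) | CC(Cl)=C=O
F10 | step 3 | 3-(benzyloxy)-4-chloro-4-methyl-2-(3-methylbut-2-en-1-yl)cyclobut-2-en-1-one, racemic | CC1(Cl)C(=O)C(CC=C(C)C)=C1OCc2ccccc2
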